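**Plan**

- Labels: ring A is the central coumarin (unprimed locants), ring B the 7-hydroxycoumarin-8-yl unit on C6 (primed), ring C the 7-hydroxycoumarin-3-yl unit on O7 (double-primed).
- First cuts: the two O–CH3 bonds, then C3''=C4'' and O1''–C2'' of ring C. C3'' carries O7 of ring A as an enol ether oxygen, so it is the α-carbon of an O7–CH2–CO2H acid, and C4''/O1'' come from a salicylaldehyde.
- Further cuts: the C6–C8' biaryl bond (Suzuki–Miyaura), the O7–CH2 bond (alkylation) and the pyranone of ring A (Pechmann on 4-bromoresorcinol). Ring B is bought as umbelliferone and iodinated at C8'.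
- Forward order: ring A pyranone, O7 alkylation, borylation; ring B iodide; biaryl bond; release of the acid; ring C pyranone; demethylation.
- Stereochemistry: the target has no stereocentre, so nothing has to be set.

Key step: step 8

Remark on the chemistry: the target SMILES gives no descriptor for the C6–C8' axis, so the axis is taken as configurationally undefined and no axial control is planned.

**Route**

Step 1
Reactants: 1 4-bromoresorcinol; 2 DL-malic acid
Product: 4 6-bromo-7-hydroxy-2H-chromen-2-one, via 3-oxopropanoic acid 3 (not isolated)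
Conditions: conc. H2SO4, 100–110 °C
Reagents that add atoms: none
Why: Pechmann condensation in its malic acid variant, in which hot sulfuric acid decarbonylates 2 to 3, this attacks the one free position of 1 that is ortho to one hydroxyl and para to the other, and the cinnamic acid formed lactonises onto the ortho hydroxyl to close the pyranone of ring A.

Step 2
Reactants: 4 6-bromo-7-hydroxy-2H-chromen-2-one; 5 tert-butyl bromoacetate
Product: 6 tert-butyl 2-[(6-bromo-2-oxo-2H-chromen-7-yl)oxy]acetate
Conditions: K2CO3, DMF, rt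
Reagents that add atoms: none
Why: Williamson ether synthesis on the only phenol of 4, whose acidity is raised by the coumarin, with a reactive α-bromo ester under carbonate conditions that leave the lactone and the tert-butyl ester untouched.

Step 3
Reactants: 6 tert-butyl 2-[(6-bromo-2-oxo-2H-chromen-7-yl)oxy]acetate
Product: 7 tert-butyl 2-{[2-oxo-6-(4,4,5,5-tetramethyl-1,3,2-dioxaborolan-2-yl)-2H-chromen-7-yl]oxy}acetate
Conditions: B2pin2, PdCl2(dppf) (cat.), KOAc, 1,4-dioxane, 90 °C
Reagents that add atoms: bis(pinacolato)diboron, CC1(C)OB(OC1(C)C)B1OC(C)(C)C(C)(C)O1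
Why: Miyaura borylation, in which the aryl bromide adds oxidatively to zerovalent palladium and the acetate-bound palladium transmetalates with the diboron, KOAc being too weak a base to promote onward coupling or to harm the esters.

Step 4
Reactants: 8 7-hydroxy-2H-chromen-2-one (umbelliferone)
Product: 9 7-hydroxy-8-iodo-2H-chromen-2-one
Conditions: I2, KI, aq NH3, 0 °C → rt; then dil. HCl
Reagents that add atoms: iodine, II
Why: Electrophilic aromatic iodination of the phenoxide, which is known to go to C8, the position ortho to O7 and most electron-rich in the umbelliferone anion.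

Step 5
Reactants: 9 7-hydroxy-8-iodo-2H-chromen-2-one
Product: 10 8-iodo-7-methoxy-2H-chromen-2-one
Conditions: MeI, K2CO3, acetone, reflux
Reagents that add atoms: iodomethane, CI
Why: Williamson methylation of the single phenol, which caps the ring B oxygen with a group that survives coupling, acid and hot anhydride.

Step 6
Reactants: 7 tert-butyl 2-{[2-oxo-6-(4,4,5,5-tetramethyl-1,3,2-dioxaborolan-2-yl)-2H-chromen-7-yl]oxy}acetate; 10 8-iodo-7-methoxy-2H-chromen-2-one
Product: 11 tert-butyl 2-{[6-(7-methoxy-2-oxo-2H-chromen-8-yl)-2-oxo-2H-chromen-7-yl]oxy}acetate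
Conditions: Pd(OAc)2 (cat.), SPhos, K3PO4, toluene/H2O (10:1), 90 °C; then dil. HCl work-up
Reagents that add atoms: none
Why: Suzuki–Miyaura cross-coupling in which the doubly ortho-substituted partner is the iodide and the boron sits on the less hindered ring, the bulky electron-rich biarylphosphine on palladium carries transmetalation and reductive elimination at the tri-ortho-substituted junction, and the acidic work-up recloses any lactone opened by the base.

Step 7
Reactants: 11 tert-butyl 2-{[6-(7-methoxy-2-oxo-2H-chromen-8-yl)-2-oxo-2H-chromen-7-yl]oxy}acetate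
Product: 12 2-{[6-(7-methoxy-2-oxo-2H-chromen-8-yl)-2-oxo-2H-chromen-7-yl]oxy}acetic acid
Conditions: TFA, CH2Cl2, rt
Reagents that add atoms: none
Why: Acidolysis of the tert-butyl ester by loss of isobutene frees the acid without hydroxide, so both lactones and the methyl ether stay intact.

Step 8
Reactants: 12 2-{[6-(7-methoxy-2-oxo-2H-chromen-8-yl)-2-oxo-2H-chromen-7-yl]oxy}acetic acid; 13 2-hydroxy-4-methoxybenzaldehyde
Product: 16 7-methoxy-3-{[6-(7-methoxy-2-oxo-2H-chromen-8-yl)-2-oxo-2H-chromen-7-yl]oxy}-2H-chromen-2-one, via mixed acetic anhydride 14 (not isolated), via 2-formyl-5-methoxyphenyl ester 15 (not isolated)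
Conditions: Ac2O, Et3N, 110 °C
Reagents that add atoms: none
Why: Acid 12 and acetic anhydride equilibrate to mixed anhydride 14, which acylates the phenol of 13 to give aryl ester 15 and thereby forms the O1''–C2'' bond. Triethylamine then enolises the α-aryloxy methylene of 15, the enolate adds to the ortho formyl group in a 6-(enolexo)-exo-trig aldol closure, and acetylation of the aldol hydroxyl followed by E1cB elimination installs C3''=C4'' and completes the pyranone of ring C. The closest known reaction type is the Perkin condensation of aryloxyacetic acids with salicylaldehydes in acetic anhydride and base, which gives 3-aryloxycoumarins. No stereocentre results, because both aldol carbons end as the sp2 atoms C3'' and C4''. The selectivity needed is condensation of the aldehyde with the aryloxyacetyl unit and not with an acetyl group, and it is secured by the higher acidity of the oxygen-substituted CH2 in an aryl ester, by the intramolecular closure, and by acyl exchange that returns O-acetylated 13 to the productive path. The methyl ethers and the two existing lactones offer no acidic or nucleophilic site under these conditions.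

Step 9
Reactants: 16 7-methoxy-3-{[6-(7-methoxy-2-oxo-2H-chromen-8-yl)-2-oxo-2H-chromen-7-yl]oxy}-2H-chromen-2-one
Product: 17 7-hydroxy-3-{[6-(7-hydroxy-2-oxo-2H-chromen-8-yl)-2-oxo-2H-chromen-7-yl]oxy}-2H-chromen-2-one
Conditions: BBr3 (excess), CH2Cl2, −78 °C → rt; then ice/H2O
Reagents that add atoms: none
Why: Lewis acid ether cleavage, in which boron binds each methoxy oxygen and bromide attacks the methyl carbon by SN2, while the C3''–O–C7 ether joins two sp2 carbons and cannot be cleaved this way and the lactones come through the aqueous work-up closed.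

**Compound list**

1 | 4-bromoresorcinol | Oc1ccc(Br)c(O)c1 | starting material
2 | DL-malic acid | OC(CC(=O)O)C(=O)O | starting material
3 | 3-oxopropanoic acid | O=CCC(=O)O | intermediate
4 | 6-bromo-7-hydroxy-2H-chromen-2-one | O=c1ccc2cc(Br)c(O)cc2o1 | intermediate
5 | tert-butyl bromoacetate | CC(C)(C)OC(=O)CBr | starting material
6 | tert-butyl 2-[(6-bromo-2-oxo-2H-chromen-7-yl)oxy]acetate | CC(C)(C)OC(=O)COc1cc2oc(=O)ccc2cc1Br | intermediate
7 | tert-butyl 2-{[2-oxo-6-(4,4,5,5-tetramethyl-1,3,2-dioxaborolan-2-yl)-2H-chromen-7-yl]oxy}acetate | CC(C)(C)OC(=O)COc1cc2oc(=O)ccc2cc1B1OC(C)(C)C(C)(C)O1 | intermediate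
8 | 7-hydroxy-2H-chromen-2-one (umbelliferone) | O=c1ccc2ccc(O)cc2o1 | starting material
9 | 7-hydroxy-8-iodo-2H-chromen-2-one | O=c1ccc2ccc(O)c(I)c2o1 | intermediate
10 | 8-iodo-7-methoxy-2H-chromen-2-one | COc1ccc2ccc(=O)oc2c1I | intermediate
11 | tert-butyl 2-{[6-(7-methoxy-2-oxo-2H-chromen-8-yl)-2-oxo-2H-chromen-7-yl]oxy}acetate | COc1ccc2ccc(=O)oc2c1-c1cc2ccc(=O)oc2cc1OCC(=O)OC(C)(C)C | intermediate
12 | 2-{[6-(7-methoxy-2-oxo-2H-chromen-8-yl)-2-oxo-2H-chromen-7-yl]oxy}acetic acid | COc1ccc2ccc(=O)oc2c1-c1cc2ccc(=O)oc2cc1OCC(=O)O | intermediate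
13 | 2-hydroxy-4-methoxybenzaldehyde | COc1ccc(C=O)c(O)c1 | starting material
14 | acetic 2-{[6-(7-methoxy-2-oxo-2H-chromen-8-yl)-2-oxo-2H-chromen-7-yl]oxy}acetic anhydride | COc1ccc2ccc(=O)oc2c1-c1cc2ccc(=O)oc2cc1OCC(=O)OC(C)=O | intermediate
15 | 2-formyl-5-methoxyphenyl 2-{[6-(7-methoxy-2-oxo-2H-chromen-8-yl)-2-oxo-2H-chromen-7-yl]oxy}acetate | COc1ccc2ccc(=O)oc2c1-c1cc2ccc(=O)oc2cc1OCC(=O)Oc1cc(OC)ccc1C=O | intermediate
16 | 7-methoxy-3-{[6-(7-methoxy-2-oxo-2H-chromen-8-yl)-2-oxo-2H-chromen-7-yl]oxy}-2H-chromen-2-one | O=c1ccc2cc(-c3c(OC)ccc4ccc(=O)oc34)c(Oc3cc4ccc(OC)cc4oc3=O)cc2o1 | intermediate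
17 | 7-hydroxy-3-{[6-(7-hydroxy-2-oxo-2H-chromen-8-yl)-2-oxo-2H-chromen-7-yl]oxy}-2H-chromen-2-one | O=c1ccc2cc(-c3c(O)ccc4ccc(=O)oc34)c(Oc3cc4ccc(O)cc4oc3=O)cc2o1 | target

**Step count**

Total: 9 steps. Longest linear sequence: 7 steps (steps 1, 2, 3, 6, 7, 8, 9); steps 4 and 5 form the ring B branch.

**Steps most likely to fail, with fallbacks**

Step 6. Transmetalation at the tri-ortho-substituted junction may be slow, so that protodeboronation of the ortho-alkoxy boronate and hydroxide-induced opening of the lactones overtake the coupling. The fallback sets out from bromide 6 and uses a base-free Stille coupling. Stannylation of 6 with hexamethylditin (Pd(PPh3)4, toluene, 100 °C) would give tert-butyl 2-{[2-oxo-6-(trimethylstannyl)-2H-chromen-7-yl]oxy}acetate F1. Coupling of this stannane with iodide 10 (Pd(PPh3)4, CuI, CsF, DMF, 50 °C) has no boron to lose and no aqueous base, and the copper-assisted transmetalation tolerates ortho substituents. It comes back to the route at 11.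

Step 8. Acetylation of the phenol of 13 may become a dead end, and the enolate of acetic anhydride may condense with the aldehyde to give the simple 7-methoxycoumarin, while the sparingly soluble acid stays outside the acyl exchange. The fallback sets out from acid 12 and forms the same two bonds in separate operations without any acetyl donor. Oxalyl chloride with catalytic DMF in CH2Cl2 would give 2-{[6-(7-methoxy-2-oxo-2H-chromen-8-yl)-2-oxo-2H-chromen-7-yl]oxy}acetyl chloride F2. Acylation of 13 with this chloride and Et3N at 0 °C would give ester 15, this time isolated. DBU in MeCN would then effect the intramolecular aldol condensation, and the fallback comes back at 16.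

Step 9. Boron may be tied up by the three lactone carbonyls, so that partly demethylated material precipitates, or long exposure may open a lactone. The fallback sets out from 9 and replaces ether cleavage by ester cleavage at the end.
- MOMCl and iPr2NEt in CH2Cl2 would give 8-iodo-7-(methoxymethoxy)-2H-chromen-2-one F3.
- Coupling with boronate 7 under the conditions of step 6 would give tert-butyl 2-({6-[7-(methoxymethoxy)-2-oxo-2H-chromen-8-yl]-2-oxo-2H-chromen-7-yl}oxy)acetate F4.
- TFA in CH2Cl2 would remove the tert-butyl ester and the acetal together to give 2-{[6-(7-hydroxy-2-oxo-2H-chromen-8-yl)-2-oxo-2H-chromen-7-yl]oxy}acetic acid F5.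
- The Perkin condensation of step 8, run with commercial 2,4-dihydroxybenzaldehyde, would acetylate both free phenols in the same flask and give 8-{7-[(7-acetoxy-2-oxo-2H-chromen-3-yl)oxy]-2-oxo-2H-chromen-6-yl}-2-oxo-2H-chromen-7-yl acetate F6.
- Mild acid methanolysis (HCl, MeOH/THF, 40 °C) of the two aryl acetates would come back to the route at 17.

**Further compounds**

F1 | step 6 | tert-butyl 2-{[2-oxo-6-(trimethylstannyl)-2H-chromen-7-yl]oxy}acetate | CC(C)(C)OC(=O)COc1cc2oc(=O)ccc2cc1[Sn](C)(C)C
F2 | step 8 | 2-{[6-(7-methoxy-2-oxo-2H-chromen-8-yl)-2-oxo-2H-chromen-7-yl]oxy}acetyl chloride | COc1ccc2ccc(=O)oc2c1-c1cc2ccc(=O)oc2cc1OCC(=O)Cl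
F3 | step 9 | 8-iodo-7-(methoxymethoxy)-2H-chromen-2-one | COCOc1ccc2ccc(=O)oc2c1I
F4 | step 9 | tert-butyl 2-({6-[7-(methoxymethoxy)-2-oxo-2H-chromen-8-yl]-2-oxo-2H-chromen-7-yl}oxy)acetate | COCOc1ccc2ccc(=O)oc2c1-c1cc2ccc(=O)oc2cc1OCC(=O)OC(C)(C)C
F5 | step 9 | 2-{[6-(7-hydroxy-2-oxo-2H-chromen-8-yl)-2-oxo-2H-chromen-7-yl]oxy}acetic acid | Oc1ccc2ccc(=O)oc2c1-c1cc2ccc(=O)oc2cc1OCC(=O)O
F6 | step 9 | 8-{7-[(7-acetoxy-2-oxo-2H-chromen-3-yl)oxy]-2-oxo-2H-chromen-6-yl}-2-oxo-2H-chromen-7-yl acetate | CC(=O)Oc1ccc2ccc(=O)oc2c1-c1cc2ccc(=O)oc2cc1Oc1cc2ccc(OC(C)=O)cc2oc1=O
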